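**Plan**

- Target: (1R,3aR,4R,5S,7aS)-3,5-diethyl-1,4,7-trimethyl-5-[(E)-2-phenylethenyl]-3a,4,5,7a-tetrahydro-1H-indene-4-carboxylic acid. The first cut opens the C2=C3 double bond of the cyclopentene (ring C1, C2, C3, C3a, C7a) to C2–SO2–C3, so this ring is carried as a six-membered thiane 1,1-dioxide.
- This is possible because C2=C3 is an endocyclic, trisubstituted alkene with no other function: its two carbons can be the α and α′ carbons of a sulfone, and extrusion inside a ring can only give the cis alkene that an open-chain precursor would need as a (Z)-trisubstituted olefin.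
- The trans-fused hexahydroisothiochromene dioxide is then cut at C7a–C3a and C5–C4 (indene numbering) by a retro-Diels–Alder step to an acyclic sulfone with an (E)-2-methylenoate and an (E,E,E)-phenyl triene. Its two C–S bonds lead back to a trienyl thiol and an α-mesyloxy ester.
- Forward: the triene chain grows from methyl (R)-3-hydroxy-2-methylpropanoate by three olefinations; sulfur is installed, alkylated and oxidised; the cyclohexene and the six-membered sulfone ring form together; the sulfone ring is contracted to the cyclopentene; the ester is cleaved.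
- Stereochemistry: C1 comes from the chiral pool. C3a, C4, C5 and C7a come from the cycloaddition (alkene geometries, ester-endo transition state, equatorial tether substituents). The temporary sulfur-bearing centre comes from methyl (R)-2-hydroxybutanoate by SN2 inversion and is erased in the contraction.

Key step: step 14

Remark: the sulfur-bearing carbon is set as (S) so that its ethyl group is equatorial in the cyclisation; any erosion there is tolerable because step 14 makes this carbon sp2.
Remark: 2-(triphenylphosphoranylidene)butanal (6) is treated as a purchasable stabilised ylide, like its propanal homologue 4.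

**Route**

Step 1
Reactants: 1 methyl (R)-3-hydroxy-2-methylpropanoate
Product: 2 methyl (R)-3-[(tert-butyldimethylsilyl)oxy]-2-methylpropanoate
Conditions: TBSCl, imidazole, DMF, 0 °C → rt
Reagents that add atoms: tert-butyldimethylsilyl chloride, CC(C)(C)[Si](C)(C)Cl
Why: Standard silylation of a primary alcohol; the silyl ether masks the carbon that will later carry sulfur through the olefinations.

Step 2
Reactants: 2 methyl (R)-3-[(tert-butyldimethylsilyl)oxy]-2-methylpropanoate
Product: 3 (R)-3-[(tert-butyldimethylsilyl)oxy]-2-methylpropanal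
Conditions: i-Bu2AlH (1.05 equiv), CH2Cl2, −78 °C
Reagents that add atoms: none
Why: Partial ester reduction; the aluminium hemiacetal is stable at −78 °C and releases the aldehyde on work-up, and the α-centre is kept by using the aldehyde cold and crude.

Step 3
Reactants: 3 (R)-3-[(tert-butyldimethylsilyl)oxy]-2-methylpropanal; 4 2-(triphenylphosphoranylidene)propanal
Product: 5 (2E,4S)-5-[(tert-butyldimethylsilyl)oxy]-2,4-dimethylpent-2-enal
Conditions: PhMe, 90 °C
Reagents that add atoms: none
Why: Wittig reaction of a formyl-stabilised ylide should give the (E)-trisubstituted enal under neutral conditions that leave the α-methyl centre untouched (the descriptor changes only through the priority rules).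

Step 4
Reactants: 5 (2E,4S)-5-[(tert-butyldimethylsilyl)oxy]-2,4-dimethylpent-2-enal; 6 2-(triphenylphosphoranylidene)butanal
Product: 7 (2E,4E,6S)-7-[(tert-butyldimethylsilyl)oxy]-2-ethyl-4,6-dimethylhepta-2,4-dienal
Conditions: PhMe, 110 °C
Reagents that add atoms: none
Why: A second Wittig homologation with the ethyl-bearing formyl ylide should again give the (E) alkene (ethyl cis to the chain), and the more hindered, more conjugated product dienal should react more slowly than 5.

Step 5
Reactants: 7 (2E,4E,6S)-7-[(tert-butyldimethylsilyl)oxy]-2-ethyl-4,6-dimethylhepta-2,4-dienal; 8 diethyl benzylphosphonate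
Product: 9 tert-butyl{[(2S,3E,5E,7E)-6-ethyl-2,4-dimethyl-8-phenylocta-3,5,7-trien-1-yl]oxy}dimethylsilane
Conditions: NaH, THF, 0 °C → rt
Reagents that add atoms: none
Why: Horner–Wadsworth–Emmons reaction of the benzylphosphonate anion, which reliably gives (E)-styrenes; the silyl ether is stable to the base.

Step 6
Reactants: 9 tert-butyl{[(2S,3E,5E,7E)-6-ethyl-2,4-dimethyl-8-phenylocta-3,5,7-trien-1-yl]oxy}dimethylsilane
Product: 10 (2S,3E,5E,7E)-6-ethyl-2,4-dimethyl-8-phenylocta-3,5,7-trien-1-ol
Conditions: Bu4NF, THF, 0 °C → rt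
Reagents that add atoms: none
Why: Fluoride cleavage of the silyl ether; nothing else in the molecule responds to fluoride.

Step 7
Reactants: 10 (2S,3E,5E,7E)-6-ethyl-2,4-dimethyl-8-phenylocta-3,5,7-trien-1-ol
Product: 11 S-[(2S,3E,5E,7E)-6-ethyl-2,4-dimethyl-8-phenylocta-3,5,7-trien-1-yl] ethanethioate
Conditions: PPh3, DIAD, AcSH, THF, 0 °C, dark
Reagents that add atoms: thioacetic acid, CC(=O)S
Why: Mitsunobu thioesterification of a primary alcohol; thioacetic acid is acidic enough for the betaine, and the stereocentre is one carbon away and unaffected.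

Step 8
Reactants: 12 methyl (R)-2-hydroxybutanoate
Product: 13 methyl (R)-2-[(methanesulfonyl)oxy]butanoate
Conditions: MsCl, Et3N, CH2Cl2, 0 °C
Reagents that add atoms: methanesulfonyl chloride, CS(=O)(=O)Cl
Why: O-Sulfonylation proceeds with retention and turns the hydroxyl into a leaving group activated by the adjacent ester.

Step 9
Reactants: 11 S-[(2S,3E,5E,7E)-6-ethyl-2,4-dimethyl-8-phenylocta-3,5,7-trien-1-yl] ethanethioate; 13 methyl (R)-2-[(methanesulfonyl)oxy]butanoate
Product: 15 methyl (2S)-2-{[(2S,3E,5E,7E)-6-ethyl-2,4-dimethyl-8-phenylocta-3,5,7-trien-1-yl]sulfanyl}butanoate, via trienyl thiol 14 (not isolated)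
Conditions: NaOMe (1.0 equiv), MeOH/THF, 0 °C, degassed; then 13, 0 °C → rt
Reagents that add atoms: none
Why: Methoxide cleaves the thioacetate to the thiolate, which should displace the α-carbonyl-activated secondary mesylate by SN2 with inversion, so (R)-13 sets the (S) sulfur-bearing centre.

Step 10
Reactants: 15 methyl (2S)-2-{[(2S,3E,5E,7E)-6-ethyl-2,4-dimethyl-8-phenylocta-3,5,7-trien-1-yl]sulfanyl}butanoate
Product: 16 (2S)-2-{[(2S,3E,5E,7E)-6-ethyl-2,4-dimethyl-8-phenylocta-3,5,7-trien-1-yl]sulfanyl}butanal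
Conditions: i-Bu2AlH (1.1 equiv), PhMe/CH2Cl2, −78 °C
Reagents that add atoms: none
Why: Partial reduction of an α-heteroatom ester; the aluminium hemiacetal, held by the neighbouring sulfur, should survive until work-up, and the aldehyde is used at once to limit enolisation.

Step 11
Reactants: 16 (2S)-2-{[(2S,3E,5E,7E)-6-ethyl-2,4-dimethyl-8-phenylocta-3,5,7-trien-1-yl]sulfanyl}butanal; 17 methyl 2-(triphenylphosphoranylidene)propanoate
Product: 18 methyl (2E,4S)-4-{[(2S,3E,5E,7E)-6-ethyl-2,4-dimethyl-8-phenylocta-3,5,7-trien-1-yl]sulfanyl}-2-methylhex-2-enoate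
Conditions: CH2Cl2, rt
Reagents that add atoms: none
Why: Wittig reaction of an ester-stabilised ylide with an α-branched aldehyde should give the (E)-2-methylenoate under neutral conditions that spare the α-thio centre.

Step 12
Reactants: 18 methyl (2E,4S)-4-{[(2S,3E,5E,7E)-6-ethyl-2,4-dimethyl-8-phenylocta-3,5,7-trien-1-yl]sulfanyl}-2-methylhex-2-enoate
Product: 19 methyl (2E,4S)-4-{[(2S,3E,5E,7E)-6-ethyl-2,4-dimethyl-8-phenylocta-3,5,7-trien-1-yl]sulfonyl}-2-methylhex-2-enoate
Conditions: 30% aq. H2O2, (NH4)6Mo7O24·4H2O (cat.), EtOH, 0 °C → rt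
Reagents that add atoms: hydrogen peroxide, OO
Why: Peroxomolybdate oxidation is selective for sulfur over unfunctionalised alkenes and should take the sulfide through the sulfoxide to the sulfone quickly enough that the allylic sulfoxide does not rearrange.

Step 13
Reactants: 19 methyl (2E,4S)-4-{[(2S,3E,5E,7E)-6-ethyl-2,4-dimethyl-8-phenylocta-3,5,7-trien-1-yl]sulfonyl}-2-methylhex-2-enoate
Product: 20 methyl (1S,4S,4aS,7S,8R,8aS)-1,7-diethyl-4,5,8-trimethyl-7-[(E)-2-phenylethenyl]-3,4,4a,7,8,8a-hexahydro-1H-isothiochromene-8-carboxylate 2,2-dioxide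
Conditions: PhMe (0.01 M), BHT (cat.), 140 °C, sealed tube
Reagents that add atoms: none
Why: Intramolecular Diels–Alder reaction of a sulfone-tethered decatriene, in which the (E)-enoate and (E,E)-diene geometries fix C7 against C8, the ester-endo, tether-exo chair transition state gives the trans ring fusion, and the equatorial preference of the C4 methyl (an axial methyl would face an axial S=O) and the C1 ethyl selects the diene face, so the chiral-pool centre sets C4a, C7, C8 and C8a.

Step 14
Reactants: 20 methyl (1S,4S,4aS,7S,8R,8aS)-1,7-diethyl-4,5,8-trimethyl-7-[(E)-2-phenylethenyl]-3,4,4a,7,8,8a-hexahydro-1H-isothiochromene-8-carboxylate 2,2-dioxide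
Product: 23 methyl (1R,3aR,4R,5S,7aS)-3,5-diethyl-1,4,7-trimethyl-5-[(E)-2-phenylethenyl]-3a,4,5,7a-tetrahydro-1H-indene-4-carboxylate, via bromo sulfone 21 (not isolated), via episulfone 22 (not isolated)
Conditions: CBr2F2, KOH/Al2O3, t-BuOH/CH2Cl2, 0 °C → rt
Reagents that add atoms: none
Why: Base removes an α-hydrogen of the cyclic sulfone (most readily at the C3 methylene) and the carbanion is brominated by CBr2F2 to 21; a second deprotonation at the tertiary α′-carbon C1 displaces bromide in a 1,3-elimination to the fused thiirane 1,1-dioxide 22, and cheletropic loss of SO2 leaves the C2=C3 double bond of the indene, so the six-membered sulfur ring becomes the cyclopentene. The closest known reaction type is the Ramberg–Bäcklund ring contraction of thiane 1,1-dioxides to cyclopentenes with in-situ halogenation. The only ring closed is the transient three-membered episulfone (3-exo-tet), and its collapse leaves the five-membered carbocycle with the new C–C bond as a double bond. No stereocentre is created: the temporary sulfur-bearing centre becomes sp2, and C1, C3a, C4, C5 and C7a of the product, none of them acidic under KOH, keep the configuration fixed in step 13, so the trans ring fusion is carried over. The selectivity needed is positional: the double bond can only form between the two carbons that flank sulfur, so it is regiodefined and necessarily cis. The hindered, non-enolisable methyl ester and the unactivated alkenes should be inert to KOH/Al2O3 at room temperature.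

Step 15
Reactants: 23 methyl (1R,3aR,4R,5S,7aS)-3,5-diethyl-1,4,7-trimethyl-5-[(E)-2-phenylethenyl]-3a,4,5,7a-tetrahydro-1H-indene-4-carboxylate
Product: 24 24-nor-spiculoic acid B, (1R,3aR,4R,5S,7aS)-3,5-diethyl-1,4,7-trimethyl-5-[(E)-2-phenylethenyl]-3a,4,5,7a-tetrahydro-1H-indene-4-carboxylic acid
Conditions: n-PrSLi, HMPA, rt; then 1 M HCl
Reagents that add atoms: none
Why: SN2 demethylation by thiolate attacks the unhindered O-methyl carbon, so it should not be slowed by the two quaternary carbons that shield the carbonyl group, and it leaves all stereocentres and alkenes alone.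

**Compound list**

1 | methyl (R)-3-hydroxy-2-methylpropanoate | OC[C@@H](C)C(=O)OC | starting material
2 | methyl (R)-3-[(tert-butyldimethylsilyl)oxy]-2-methylpropanoate | CC(C)(C)[Si](C)(C)OC[C@@H](C)C(=O)OC | intermediate
3 | (R)-3-[(tert-butyldimethylsilyl)oxy]-2-methylpropanal | CC(C)(C)[Si](C)(C)OC[C@@H](C)C=O | intermediate
4 | 2-(triphenylphosphoranylidene)propanal | CC(C=O)=P(c1ccccc1)(c1ccccc1)c1ccccc1 | starting material
5 | (2E,4S)-5-[(tert-butyldimethylsilyl)oxy]-2,4-dimethylpent-2-enal | CC(C)(C)[Si](C)(C)OC[C@@H](C)/C=C(C)/C=O | intermediate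
6 | 2-(triphenylphosphoranylidene)butanal | CCC(C=O)=P(c1ccccc1)(c1ccccc1)c1ccccc1 | starting material
7 | (2E,4E,6S)-7-[(tert-butyldimethylsilyl)oxy]-2-ethyl-4,6-dimethylhepta-2,4-dienal | CC(C)(C)[Si](C)(C)OC[C@@H](C)/C=C(C)/C=C(CC)/C=O | intermediate
8 | diethyl benzylphosphonate | CCOP(=O)(Cc1ccccc1)OCC | starting material
9 | tert-butyl{[(2S,3E,5E,7E)-6-ethyl-2,4-dimethyl-8-phenylocta-3,5,7-trien-1-yl]oxy}dimethylsilane | CC(C)(C)[Si](C)(C)OC[C@@H](C)/C=C(C)/C=C(CC)/C=C/c1ccccc1 | intermediate
10 | (2S,3E,5E,7E)-6-ethyl-2,4-dimethyl-8-phenylocta-3,5,7-trien-1-ol | OC[C@@H](C)/C=C(C)/C=C(CC)/C=C/c1ccccc1 | intermediate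
11 | S-[(2S,3E,5E,7E)-6-ethyl-2,4-dimethyl-8-phenylocta-3,5,7-trien-1-yl] ethanethioate | CC(=O)SC[C@@H](C)/C=C(C)/C=C(CC)/C=C/c1ccccc1 | intermediate
12 | methyl (R)-2-hydroxybutanoate | CC[C@@H](O)C(=O)OC | starting material
13 | methyl (R)-2-[(methanesulfonyl)oxy]butanoate | CC[C@@H](OS(C)(=O)=O)C(=O)OC | intermediate
14 | (2S,3E,5E,7E)-6-ethyl-2,4-dimethyl-8-phenylocta-3,5,7-triene-1-thiol (as its sodium thiolate in the flask) | SC[C@@H](C)/C=C(C)/C=C(CC)/C=C/c1ccccc1 | intermediate
15 | methyl (2S)-2-{[(2S,3E,5E,7E)-6-ethyl-2,4-dimethyl-8-phenylocta-3,5,7-trien-1-yl]sulfanyl}butanoate | COC(=O)[C@H](CC)SC[C@@H](C)/C=C(C)/C=C(CC)/C=C/c1ccccc1 | intermediate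
16 | (2S)-2-{[(2S,3E,5E,7E)-6-ethyl-2,4-dimethyl-8-phenylocta-3,5,7-trien-1-yl]sulfanyl}butanal | O=C[C@H](CC)SC[C@@H](C)/C=C(C)/C=C(CC)/C=C/c1ccccc1 | intermediate
17 | methyl 2-(triphenylphosphoranylidene)propanoate | COC(=O)C(C)=P(c1ccccc1)(c1ccccc1)c1ccccc1 | starting material
18 | methyl (2E,4S)-4-{[(2S,3E,5E,7E)-6-ethyl-2,4-dimethyl-8-phenylocta-3,5,7-trien-1-yl]sulfanyl}-2-methylhex-2-enoate | COC(=O)/C(C)=C/[C@H](CC)SC[C@@H](C)/C=C(C)/C=C(CC)/C=C/c1ccccc1 | intermediate
19 | methyl (2E,4S)-4-{[(2S,3E,5E,7E)-6-ethyl-2,4-dimethyl-8-phenylocta-3,5,7-trien-1-yl]sulfonyl}-2-methylhex-2-enoate | COC(=O)/C(C)=C/[C@H](CC)S(=O)(=O)C[C@@H](C)/C=C(C)/C=C(CC)/C=C/c1ccccc1 | intermediate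
20 | methyl (1S,4S,4aS,7S,8R,8aS)-1,7-diethyl-4,5,8-trimethyl-7-[(E)-2-phenylethenyl]-3,4,4a,7,8,8a-hexahydro-1H-isothiochromene-8-carboxylate 2,2-dioxide (trans-fused, C1 ethyl and C4 methyl equatorial) | CC[C@@H]1S(=O)(=O)C[C@@H](C)[C@@H]2C(C)=C[C@@](/C=C/c3ccccc3)(CC)[C@](C)(C(=O)OC)[C@@H]12 | intermediate
21 | 3-bromo derivative of 20 (bromine on the ring CH2 next to sulfur; other centres as in 20; either configuration at C3) | CC[C@@H]1S(=O)(=O)C(Br)[C@@H](C)[C@@H]2C(C)=C[C@@](/C=C/c3ccccc3)(CC)[C@](C)(C(=O)OC)[C@@H]12 | intermediate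
22 | episulfone: thiirane 1,1-dioxide fused across C2–C3 of the skeleton of 23 (C2 and C3 bonded to each other and both to SO2; other centres as in 20; configuration at the two thiirane carbons not defined) | CCC12C(S1(=O)=O)[C@@H](C)[C@@H]3C(C)=C[C@@](/C=C/c4ccccc4)(CC)[C@](C)(C(=O)OC)[C@@H]23 | intermediate
23 | methyl (1R,3aR,4R,5S,7aS)-3,5-diethyl-1,4,7-trimethyl-5-[(E)-2-phenylethenyl]-3a,4,5,7a-tetrahydro-1H-indene-4-carboxylate | CCC1=C[C@@H](C)[C@@H]2C(C)=C[C@@](/C=C/c3ccccc3)(CC)[C@](C)(C(=O)OC)[C@@H]12 | intermediate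
24 | 24-nor-spiculoic acid B, (1R,3aR,4R,5S,7aS)-3,5-diethyl-1,4,7-trimethyl-5-[(E)-2-phenylethenyl]-3a,4,5,7a-tetrahydro-1H-indene-4-carboxylic acid | CCC1=C[C@@H](C)[C@@H]2C(C)=C[C@@](/C=C/c3ccccc3)(CC)[C@](C)(C(=O)O)[C@@H]12 | target

**Step count and risks**

Total step count: 15. Longest linear sequence: 14 (steps 1–7 and 9–15; step 8 prepares the mesylate fragment).

Steps most likely to fail:

Step 13. The cycloaddition may discriminate poorly between the ester-endo (trans-fused) and ester-exo (cis-fused) transition states. At the temperature a trisubstituted ester dienophile needs, a 1,5-hydrogen shift in the ethyl-substituted diene or a 1,3-migration of the allylic sulfonyl group may also compete. The fallback raises the dienophile to the aldehyde level and cyclises under Lewis acid at low temperature. It sets out from 19: reduction with i-Bu2AlH (CH2Cl2, −78 °C) should give the sulfonyl allylic alcohol F1, MnO2 the sulfonyl enal F2, and Me2AlCl (CH2Cl2, −40 °C) the aldehyde-endo cycloadduct, the bicyclic sulfone aldehyde F3. NaClO2/NaH2PO4/2-methyl-2-butene should then give the bicyclic sulfone acid F4, and Me3SiCHN2 (MeOH/PhMe) returns the route to 20.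

Step 14. The in-situ bromination may run on to a dibromide at the C3 methylene, the axial tertiary hydrogen at C1 may be removed too slowly for the 1,3-elimination, or halocarbene may be captured by the electron-rich alkenes. The fallback closes the cyclopentene directly by an all-carbon intramolecular Diels–Alder reaction. It sets out from 10: Dess–Martin oxidation (NaHCO3, CH2Cl2, 0 °C) should give the β,γ-unsaturated trienal F5, used cold and at once. Stork–Zhao olefination with Ph3P=C(I)Et (from propyltriphenylphosphonium bromide, n-BuLi, I2, then NaN(SiMe3)2, THF, −78 °C) should give the (Z)-vinyl iodide F6. Suzuki–Miyaura coupling with methyl (E)-2-methyl-3-(4,4,5,5-tetramethyl-1,3,2-dioxaborolan-2-yl)prop-2-enoate (Pd(PPh3)4, K3PO4, THF/H2O) should give the (2E,4Z)-pentaene ester F7, and heating F7 in PhMe returns the route to 23.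

Step 4. The stabilised formyl ylide may add too slowly to the hindered conjugated enal, and the product dienal may be homologated a second time. The fallback brings in the two carbons and the ethyl branch at the ester level. It sets out from 5: Horner–Wadsworth–Emmons reaction with triethyl 2-phosphonobutanoate (NaH, THF, 0 °C → rt) should give the silyloxy dienoate F8, i-Bu2AlH (CH2Cl2, −78 °C) the silyloxy dienol F9, and MnO2 (CH2Cl2, rt) returns the route to 7.

**Further compounds**

F1 | step 13 | (2E,4S)-4-{[(2S,3E,5E,7E)-6-ethyl-2,4-dimethyl-8-phenylocta-3,5,7-trien-1-yl]sulfonyl}-2-methylhex-2-en-1-ol | OC/C(C)=C/[C@H](CC)S(=O)(=O)C[C@@H](C)/C=C(C)/C=C(CC)/C=C/c1ccccc1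
F2 | step 13 | (2E,4S)-4-{[(2S,3E,5E,7E)-6-ethyl-2,4-dimethyl-8-phenylocta-3,5,7-trien-1-yl]sulfonyl}-2-methylhex-2-enal | O=C/C(C)=C/[C@H](CC)S(=O)(=O)C[C@@H](C)/C=C(C)/C=C(CC)/C=C/c1ccccc1
F3 | step 13 | (1S,4S,4aS,7S,8R,8aS)-1,7-diethyl-4,5,8-trimethyl-7-[(E)-2-phenylethenyl]-3,4,4a,7,8,8a-hexahydro-1H-isothiochromene-8-carbaldehyde 2,2-dioxide | CC[C@@H]1S(=O)(=O)C[C@@H](C)[C@@H]2C(C)=C[C@@](/C=C/c3ccccc3)(CC)[C@](C)(C=O)[C@@H]12
F4 | step 13 | (1S,4S,4aS,7S,8R,8aS)-1,7-diethyl-4,5,8-trimethyl-7-[(E)-2-phenylethenyl]-3,4,4a,7,8,8a-hexahydro-1H-isothiochromene-8-carboxylic acid 2,2-dioxide | CC[C@@H]1S(=O)(=O)C[C@@H](C)[C@@H]2C(C)=C[C@@](/C=C/c3ccccc3)(CC)[C@](C)(C(=O)O)[C@@H]12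
F5 | step 14 | (2S,3E,5E,7E)-6-ethyl-2,4-dimethyl-8-phenylocta-3,5,7-trienal | O=C[C@@H](C)/C=C(C)/C=C(CC)/C=C/c1ccccc1
F6 | step 14 | [(1E,3E,5E,7S,8Z)-3-ethyl-9-iodo-5,7-dimethylundeca-1,3,5,8-tetraen-1-yl]benzene | CC/C(I)=C/[C@@H](C)/C=C(C)/C=C(CC)/C=C/c1ccccc1
F7 | step 14 | methyl (2E,4Z,6S,7E,9E,11E)-4,10-diethyl-2,6,8-trimethyl-12-phenyldodeca-2,4,7,9,11-pentaenoate | COC(=O)/C(C)=C/C(CC)=C\[C@@H](C)/C=C(C)/C=C(CC)/C=C/c1ccccc1
F8 | step 4 | ethyl (2E,4E,6S)-7-[(tert-butyldimethylsilyl)oxy]-2-ethyl-4,6-dimethylhepta-2,4-dienoate | CC(C)(C)[Si](C)(C)OC[C@@H](C)/C=C(C)/C=C(CC)/C(=O)OCC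
F9 | step 4 | (2E,4E,6S)-7-[(tert-butyldimethylsilyl)oxy]-2-ethyl-4,6-dimethylhepta-2,4-dien-1-ol | CC(C)(C)[Si](C)(C)OC[C@@H](C)/C=C(C)/C=C(CC)/CO
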